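The number to hold is 3.60 h: the mean contact time, which is the time an evenly dosed portion spends in the flask on average, the run time less half the dosing time.

| setting | Tuesday's | Sunday's | south-west | west | north-east | south |
|---|---|---|---|---|---|---|
| substrate | 0.10 M | 0.10 M | 0.10 M | 0.10 M | 0.10 M (fed, over 4.80 h) | 0.10 M |
| reagent | 0.15 M | 0.075 M | 0.150 M | 0.150 M | 0.150 M | 0.150 M (fed, over 4.80 h) |
| remark | run made earlier | run made earlier | everything together in a closed stirred flask, run for 6.0 h | one stirred flow tank at steady state, fed with the mixture as stated, mean residence time 6.0 h | all but substrate at the start; substrate goes in evenly over 4.80 h, the run ends at 6.0 h | a stirred flask in which reagent is dosed at a steady rate over 4.80 h without added volume, worked up at 6.0 h |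
| time |  |  | 6.0 h |  | 6.0 h | 6.0 h |

Tuesday's run (percent of the substrate charged)

| time / h | target / % | substrate / % |
|---|---|---|
| 0.500 | 25 | 71 |
| 1.00 | 35 | 56 |
| 2.50 | 51 | 40 |
| 6.00 | 64 | 21 |

Sunday's run (percent of the substrate charged)

| time / min | target / % | substrate / % |
|---|---|---|
| 25.0 | 11 | 85 |
| 50.0 | 16 | 79 |
| 80.0 | 23 | 71 |
| 120 | 26 | 67 |

(scatter of a reading: 1.5 percentage points)

- the stated concentrations are those of everything mixed, before any reaction; amounts are the same in each set-up
- the feed brings no volume worth counting
- the earlier runs were made in a closed, stirred flask
- a reading or a percentage of target counts all its forms, free or not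
- a reading of substrate is of its free form alone

* the set-up with the highest amount of target at the outlet or at the end, in percent of the substrate put in ("none" if the first two lie within 2 percentage points) (south-west / west / north-east / south / none)
* amount of target at the outlet or at the end, in percent of the substrate put in, south-west
* amount of target at the outlet or at the end, in percent of the substrate put in, west
* amount of target at the outlet or at the end, in percent of the substrate put in, north-east
* amount of target at the outlet or at the end, in percent of the substrate put in, south

The first readings show substrate falling at 0.685 h⁻¹ in Tuesday's run and 0.390 h⁻¹ in Sunday's. That is twice as fast on twice the reagent, so the reagent concentration reads as order one. The reckoning made here takes a dosed flask to stand on the closed-flask curve at its contact time, whichever partner is dosed.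

Turned round, a dosed flask could beat the closed one only if target at 3.60 h on that curve stood above target at 6.0 h, a peak already passed. Tuesday's readings, from the recipe of south-west, show a rise instead. Between 51% and 64%, target at the contact time interpolates to 55.1%, which is 8.9 percentage points below the last reading, with a scatter of 1.5 points. This reckoning therefore gives 64% for south-west and 55.1% for north-east and for south, and puts no number on west.

The forecast names south-west, with 63% for south-west, 46% for west, 40% for north-east and 55% for south. The two part at north-east, where the forecast holds that “reagent decays before substrate arrives” and gives 40% against the 55.1% reckoned here.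

The flasks give 63.4% in south-west, 49.6% in west, 54.8% in north-east and 54.3% in south, so south-west is best. In north-east at 3.00 h, reagent stood at 60.0% of its own charge. The contact time of 3.60 h had given 55.1%, which is 0.30 points above north-east and 0.80 points above south.

    reagent + target ⇌ idle adduct, settled at all times (K = 303 M⁻¹)
    substrate + reagent ⇌ target (K = 105 M⁻¹, k = 0.00124 M⁻¹ s⁻¹)
    substrate + reagent ⇌ isomer of the product (K = 15.8 M⁻¹, k = 3.07 × 10⁻⁴ M⁻¹ s⁻¹)

The neighbour of south-west charged with 0.060 M of substrate has no dosing, so its contact time is 6.0 h, and with the reagent of Tuesday's run and substrate taken as order one, the curve gives 64%. The flask gives 75.5%, which is higher, with 36% of its reagent left.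

Readings and results stem from a simulated flask for substances that don't exist, noise included.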